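**Retrosynthetic overview**
1. Both imidazol-2-yl–CH2 bonds are cut last: the target goes back to 2-(3-formylphenoxy)-5-methoxybenzaldehyde and two 2-lithio-1-SEM-imidazoles (addition, deoxygenation, SEM removal), so the imidazole rings arrive intact.
2. The strategy rests on ring A: the diaryl-ether oxygen sits on C1, the benzylic carbon on the adjacent C2, and the methoxy group on C4, para to the oxygen.
3. That pattern is what an oxygen-bearing alkyne carbon leaves when it bonds to the ester-bearing C3 of a 5-methoxy-2-pyrone. Ring A is therefore made by [4+2] cycloaddition and CO2 loss between the ethynyl ether of ring B and methyl 5-methoxy-2-oxo-2H-pyran-3-carboxylate, forming C1–C2 and C5–C6.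
4. Ring B is bought as 3-hydroxybenzaldehyde (dichlorovinyl ether, acetal, ynol ether); the pyrone comes from methoxyacetaldehyde dimethyl acetal, DMF and dimethyl malonate.
5. Ring order: pyrone ring (step 3), ring A grown onto the ring B oxygen (step 7), the two imidazoles attached (step 11).

Key step: step 7

Remark: the push–pull alkenes 2, 3, 5, 6 and 7 are written in their expected geometries, which interconvert easily and do not affect the outcome. The two carbinol centres of 25 and 26 are not controlled and are removed in step 12; the target is achiral. SEM = 2-(trimethylsilyl)ethoxymethyl.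

**Route**

Step 1
Reactants: 1 1,1,2-trimethoxyethane (methoxyacetaldehyde dimethyl acetal)
Product: 3 (Z)-3-(dimethylamino)-2-methoxyprop-2-enal, via methoxypropeniminium salt 2 (not isolated)
Conditions: POCl3 (2.2 equiv), DMF, 0 to 70 °C; then aq. K2CO3, 50 °C
Reagents that add atoms: N,N-dimethylformamide, CN(C)C=O; water, O
Why: Vilsmeier–Haack formylation: the acetal loses methanol to 1,2-dimethoxyethene, the chloroiminium ion formylates it at carbon to give salt 2, and basic hydrolysis should give the vinylogous formamide, the established route from alkoxyacetaldehyde acetals to 2-alkoxy-3-(dimethylamino)acroleins.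

Step 2
Reactants: 3 (Z)-3-(dimethylamino)-2-methoxyprop-2-enal; 4 dimethyl malonate
Product: 6 dimethyl 2-[(Z)-3-(dimethylamino)-2-methoxyprop-2-en-1-ylidene]propanedioate, via O-methyl iminium methyl sulfate 5 (not isolated)
Conditions: Me2SO4 (1.05 equiv), CH2Cl2, 40 °C; then 4, NaOMe, MeOH, 0 °C to rt
Reagents that add atoms: none
Why: O-methylation makes the carbonyl carbon of the vinylogous amide electrophilic, so sodium dimethyl malonate should add there and lose methanol in a Knoevenagel-type condensation to the push–pull diene.

Step 3
Reactants: 6 dimethyl 2-[(Z)-3-(dimethylamino)-2-methoxyprop-2-en-1-ylidene]propanedioate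
Product: 8 methyl 5-methoxy-2-oxo-2H-pyran-3-carboxylate, via hydroxydiene diester 7 (not isolated)
Conditions: 2 M aq. HCl, AcOH, 60 °C
Reagents that add atoms: water, O
Why: Acid hydrolysis of the enamine terminus gives enol 7, which should lactonize 6-exo-trig onto the cis ester with loss of methanol, the same closure that turns alkoxyallylidene malonates into 3-carbomethoxy-2-pyrones; the liberated amine stays protonated and cannot open the pyrone.

Step 4
Reactants: 9 3-hydroxybenzaldehyde; 10 trichloroethylene
Product: 12 3-[(E)-1,2-dichloroethenoxy]benzaldehyde, via dichloroacetylene 11 (not isolated)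
Conditions: K2CO3 (2 equiv), DMF, 70 °C
Reagents that add atoms: none
Why: K2CO3 converts trichloroethylene into dichloroacetylene, to which the phenoxide adds in anti fashion, the standard preparation of aryl (E)-1,2-dichlorovinyl ethers; the non-enolizable aldehyde is inert.

Step 5
Reactants: 12 3-[(E)-1,2-dichloroethenoxy]benzaldehyde
Product: 13 1-[(E)-1,2-dichloroethenoxy]-3-(dimethoxymethyl)benzene
Conditions: HC(OMe)3, MeOH, p-TsOH·H2O (cat.), rt; Et3N quench
Reagents that add atoms: methanol, CO; trimethyl orthoformate, COC(OC)OC
Why: Acid-catalysed acetalization driven by the orthoformate as water scavenger masks the aldehyde against n-BuLi, and the electron-poor dichlorovinyl ether should tolerate the mild anhydrous acid.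

Step 6
Reactants: 13 1-[(E)-1,2-dichloroethenoxy]-3-(dimethoxymethyl)benzene
Product: 16 1-(dimethoxymethyl)-3-(ethynyloxy)benzene, via chloroethynyl ether 14 (not isolated), via lithium acetylide 15 (not isolated)
Conditions: n-BuLi (2.3 equiv), THF, −78 to −40 °C; then H2O, −78 °C; cold work-up, used at once as a toluene solution
Reagents that add atoms: none
Why: In the dichlorovinyl ether route to ynol ethers, vinylic deprotonation and loss of LiCl give the chloroalkyne, chlorine–lithium exchange gives the acetylide, and protonation by water gives the terminal aryl ynol ether; the acetal is inert to the base.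

Step 7
Reactants: 16 1-(dimethoxymethyl)-3-(ethynyloxy)benzene; 8 methyl 5-methoxy-2-oxo-2H-pyran-3-carboxylate
Product: 18 methyl 2-[3-(dimethoxymethyl)phenoxy]-5-methoxybenzoate, via bridged lactone 17 (not isolated)
Conditions: toluene, 100 °C, 16 (2 equiv) added slowly, BHT (cat.)
Reagents that add atoms: none
Why: The ynol ether is an electron-rich 2π partner and the 3-carbomethoxy-2-pyrone an electron-poor 4π partner, so a concerted but asynchronous inverse-electron-demand [4+2] cycloaddition across pyrone C3 and C6 should give the 2-oxabicyclo[2.2.2]octadienone 17, which should lose CO2 by retro-[4+2] at the reaction temperature and aromatize to 18. The closest known reaction type is the benzoate synthesis from 3-alkoxycarbonyl-2-pyrones and ketene acetals, ynamines or alkoxyalkynes by cycloaddition and decarboxylation. Ring A is closed intermolecularly in [4+2] mode, its C1–C2 and C5–C6 bonds forming in the cycloaddition and its aromatic sextet in the cycloreversion. No stereocentre remains, because the two bridgehead centres of 17 disappear with CO2. The step needs one regiochemistry, the unsubstituted alkyne carbon to pyrone C6 and the oxygen-bearing carbon to the ester-bearing C3; the nucleophilic β-carbon of the ynol ether and the vinylogous acceptor position C6 of the pyrone, activated by both carbonyl groups, secure it and place the ester ortho and the methoxy group para to the aryloxy group. The 5-methoxy group slows the diene without reversing its polarization, hence heating with slow addition of excess 16 so that the cycloaddition outruns self-reaction of the alkyne.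

Step 8
Reactants: 18 methyl 2-[3-(dimethoxymethyl)phenoxy]-5-methoxybenzoate
Product: 20 3-[2-(hydroxymethyl)-4-methoxyphenoxy]benzaldehyde, via benzylic alcohol acetal 19 (not isolated)
Conditions: LiAlH4, THF, 0 °C; then 1 M aq. HCl, THF, rt
Reagents that add atoms: water, O
Why: Hydride reduction takes the ester to the primary alcohol while the acetal is inert, and the acidic work-up should hydrolyse the aryl dimethyl acetal to the aldehyde.

Step 9
Reactants: 20 3-[2-(hydroxymethyl)-4-methoxyphenoxy]benzaldehyde
Product: 21 2-(3-formylphenoxy)-5-methoxybenzaldehyde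
Conditions: MnO2 (activated, excess), CH2Cl2, rt
Reagents that add atoms: none
Why: Activated MnO2 oxidizes benzylic alcohols selectively to aldehydes without over-oxidation and leaves the diaryl ether untouched.

Step 10
Reactants: 22 imidazole
Product: 23 1-{[2-(trimethylsilyl)ethoxy]methyl}-1H-imidazole (1-SEM-imidazole)
Conditions: NaH, THF, 0 °C; then SEM-Cl, 0 °C to rt
Reagents that add atoms: 2-(trimethylsilyl)ethoxymethyl chloride, C[Si](C)(C)CCOCCl
Why: N-alkylation of sodium imidazolide with the chloromethyl ether is a standard SN2 protection, and the SEM group directs lithiation to C2.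

Step 11
Reactants: 21 2-(3-formylphenoxy)-5-methoxybenzaldehyde; 23 1-SEM-imidazole
Product: 25 [2-(3-{hydroxy[1-(SEM)imidazol-2-yl]methyl}phenoxy)-5-methoxyphenyl][1-(SEM)imidazol-2-yl]methanol (mixture of diastereomers), via 2-lithio-1-SEM-imidazole 24 (not isolated)
Conditions: 23 (2.6 equiv), n-BuLi (2.5 equiv), THF, −78 °C; then 21, −78 to 0 °C; H2O
Reagents that add atoms: none
Why: C2 lithiation of the N-protected imidazole and 1,2-addition of the organolithium to both non-enolizable aldehydes should form both imidazole–carbon bonds at once; the two new carbinol centres are set without control and are removed in the next step.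

Step 12
Reactants: 25 bis-carbinol
Product: 27 2-{3-[4-methoxy-2-({1-SEM-1H-imidazol-2-yl}methyl)phenoxy]benzyl}-1-SEM-1H-imidazole, via bis(benzylic chloride) 26 (not isolated)
Conditions: SOCl2, CH2Cl2, 0 to 40 °C; evaporate; then Zn dust, AcOH, rt
Reagents that add atoms: none
Why: SOCl2 should convert both benzylic carbinols into chlorides while the imidazole nitrogens take up the HCl, and zinc in acetic acid should reduce the activated benzylic C–Cl bonds by electron transfer and protonation, a chlorination and reductive dehalogenation sequence that also removes both stereocentres.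

Step 13
Reactants: 27 bis-SEM lepidine C
Product: 28 lepidine C, 2-{3-[2-(1H-imidazol-2-ylmethyl)-4-methoxyphenoxy]benzyl}-1H-imidazole
Conditions: 3 M aq. HCl, EtOH, 80 °C; then aq. NaHCO3
Reagents that add atoms: none
Why: Acid hydrolysis of the N,O-acetal releases 2-(trimethylsilyl)ethanol and formaldehyde and frees both imidazole N–H groups, while the aryl methyl ether and the diaryl ether are stable to hot dilute HCl.

**Compound list**
1 | 1,1,2-trimethoxyethane | COCC(OC)OC | starting material
2 | N-[(Z)-2,3-dimethoxyprop-2-en-1-ylidene]-N-methylmethanaminium dichlorophosphate (not isolated) | CO/C=C(\OC)C=[N+](C)C.[O-]P(Cl)(Cl)=O | intermediate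
3 | (Z)-3-(dimethylamino)-2-methoxyprop-2-enal | CN(C)/C=C(\OC)C=O | intermediate
4 | dimethyl malonate | COC(=O)CC(=O)OC | starting material
5 | N-[(Z)-2,3-dimethoxyprop-2-en-1-ylidene]-N-methylmethanaminium methyl sulfate (not isolated) | CO/C=C(\OC)C=[N+](C)C.COS(=O)(=O)[O-] | intermediate
6 | dimethyl 2-[(Z)-3-(dimethylamino)-2-methoxyprop-2-en-1-ylidene]propanedioate | CN(C)/C=C(\OC)C=C(C(=O)OC)C(=O)OC | intermediate
7 | dimethyl 2-[(E)-3-hydroxy-2-methoxyprop-2-en-1-ylidene]propanedioate (not isolated) | O/C=C(/OC)C=C(C(=O)OC)C(=O)OC | intermediate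
8 | methyl 5-methoxy-2-oxo-2H-pyran-3-carboxylate | COC(=O)C1=CC(OC)=COC1=O | intermediate
9 | 3-hydroxybenzaldehyde | O=Cc1cccc(O)c1 | starting material
10 | trichloroethylene | ClC=C(Cl)Cl | starting material
11 | dichloroacetylene (not isolated) | ClC#CCl | intermediate
12 | 3-[(E)-1,2-dichloroethenoxy]benzaldehyde | O=Cc1cccc(O/C(Cl)=C\Cl)c1 | intermediate
13 | 1-[(E)-1,2-dichloroethenoxy]-3-(dimethoxymethyl)benzene | COC(OC)c1cccc(O/C(Cl)=C\Cl)c1 | intermediate
14 | 1-[(chloroethynyl)oxy]-3-(dimethoxymethyl)benzene (not isolated) | COC(OC)c1cccc(OC#CCl)c1 | intermediate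
15 | lithium {[3-(dimethoxymethyl)phenoxy]ethynide} (not isolated) | COC(OC)c1cccc(OC#C[Li])c1 | intermediate
16 | 1-(dimethoxymethyl)-3-(ethynyloxy)benzene | COC(OC)c1cccc(OC#C)c1 | intermediate
17 | methyl 5-[3-(dimethoxymethyl)phenoxy]-7-methoxy-3-oxo-2-oxabicyclo[2.2.2]octa-5,7-diene-4-carboxylate (racemic, not isolated) | COC(=O)C12C=C(OC)C(OC1=O)C=C2Oc1cccc(C(OC)OC)c1 | intermediate
18 | methyl 2-[3-(dimethoxymethyl)phenoxy]-5-methoxybenzoate | COC(=O)c1cc(OC)ccc1Oc1cccc(C(OC)OC)c1 | intermediate
19 | {2-[3-(dimethoxymethyl)phenoxy]-5-methoxyphenyl}methanol (not isolated) | COc1ccc(Oc2cccc(C(OC)OC)c2)c(CO)c1 | intermediate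
20 | 3-[2-(hydroxymethyl)-4-methoxyphenoxy]benzaldehyde | COc1ccc(Oc2cccc(C=O)c2)c(CO)c1 | intermediate
21 | 2-(3-formylphenoxy)-5-methoxybenzaldehyde | COc1ccc(Oc2cccc(C=O)c2)c(C=O)c1 | intermediate
22 | imidazole | c1c[nH]cn1 | starting material
23 | 1-{[2-(trimethylsilyl)ethoxy]methyl}-1H-imidazole | C[Si](C)(C)CCOCn1ccnc1 | intermediate
24 | 2-lithio-1-{[2-(trimethylsilyl)ethoxy]methyl}-1H-imidazole (not isolated) | [Li]c1nccn1COCC[Si](C)(C)C | intermediate
25 | [2-(3-{hydroxy[1-(SEM)imidazol-2-yl]methyl}phenoxy)-5-methoxyphenyl][1-(SEM)imidazol-2-yl]methanol, mixture of diastereomers, both centres unassigned | COc1ccc(Oc2cccc(C(O)c3nccn3COCC[Si](C)(C)C)c2)c(C(O)c2nccn2COCC[Si](C)(C)C)c1 | intermediate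
26 | bis(benzylic chloride) corresponding to 25, mixture of diastereomers (not isolated) | COc1ccc(Oc2cccc(C(Cl)c3nccn3COCC[Si](C)(C)C)c2)c(C(Cl)c2nccn2COCC[Si](C)(C)C)c1 | intermediate
27 | 2-{3-[4-methoxy-2-({1-SEM-1H-imidazol-2-yl}methyl)phenoxy]benzyl}-1-SEM-1H-imidazole | COc1ccc(Oc2cccc(Cc3nccn3COCC[Si](C)(C)C)c2)c(Cc2nccn2COCC[Si](C)(C)C)c1 | intermediate
28 | lepidine C, 2-{3-[2-(1H-imidazol-2-ylmethyl)-4-methoxyphenoxy]benzyl}-1H-imidazole (achiral) | COc1ccc(Oc2cccc(Cc3ncc[nH]3)c2)c(Cc2ncc[nH]2)c1 | target

**Count**
Total steps: 13. Longest linear sequence: 9 steps (steps 1–3 or steps 4–6, then 7, 8, 9, 11, 12, 13).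

**Steps most likely to fail**

Step 7. The 5-methoxy donor may slow the cycloaddition so much that thermal self-reaction of the ynol ether consumes it first. The fallback gives up the cycloaddition and makes the diaryl ether bond directly by Ullmann coupling. It sets out from 9: coupling of 9 with commercial methyl 2-bromo-5-methoxybenzoate (COC(=O)c1cc(OC)ccc1Br) under CuI (cat.), N,N-dimethylglycine, Cs2CO3, dioxane, 90 °C should give methyl 2-(3-formylphenoxy)-5-methoxybenzoate F1, the ortho ester assisting the copper-mediated substitution. Acetalization of F1 with HC(OMe)3, MeOH and catalytic p-TsOH then comes back to the route at 18.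

Step 6. The terminal ynol ether may hydrate or oligomerize during the aqueous quench and concentration. The fallback stores the alkyne in a silyl-capped form and releases it without acid. It sets out from 13: the n-BuLi sequence is run as before, but acetylide 15 is quenched with Me3SiCl to give {[3-(dimethoxymethyl)phenoxy]ethynyl}trimethylsilane F2, which should tolerate chromatography and cold storage. Just before the cycloaddition, F2 is desilylated with K2CO3 in MeOH at 0 °C and extracted into toluene, which comes back to the route at 16.

Step 12. The benzylic chlorides may undergo acetolysis, or the SEM groups may be lost under HCl, before zinc reduction is complete, leaving oxygenated or partly deprotected mixtures. The fallback removes the oxygen at the ketone level. It sets out from 25: MnO2 in CH2Cl2 should oxidize both carbinols to the diketone [2-(3-{[1-(SEM)imidazol-2-yl]carbonyl}phenoxy)-5-methoxyphenyl][1-(SEM)imidazol-2-yl]methanone F3. Hydrazine hydrate in EtOH at 80 °C should give the bis-hydrazone of that diketone F4, and KOtBu in DMSO (Wolff–Kishner reduction) should convert it to the bis-methylene compound, which comes back to the route at 27.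

**Further compounds**
F1 | step 7 | methyl 2-(3-formylphenoxy)-5-methoxybenzoate | COC(=O)c1cc(OC)ccc1Oc1cccc(C=O)c1
F2 | step 6 | {[3-(dimethoxymethyl)phenoxy]ethynyl}trimethylsilane | COC(OC)c1cccc(OC#C[Si](C)(C)C)c1
F3 | step 12 | [2-(3-{[1-(SEM)imidazol-2-yl]carbonyl}phenoxy)-5-methoxyphenyl][1-(SEM)imidazol-2-yl]methanone | COc1ccc(Oc2cccc(C(=O)c3nccn3COCC[Si](C)(C)C)c2)c(C(=O)c2nccn2COCC[Si](C)(C)C)c1
F4 | step 12 | bis-hydrazone of F3 (E/Z mixture at both C=N bonds) | COc1ccc(Oc2cccc(C(=NN)c3nccn3COCC[Si](C)(C)C)c2)c(C(=NN)c2nccn2COCC[Si](C)(C)C)c1
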